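The cyclohexenone (C1 ketone, C2 bearing C7H2OH, C3, C4 propanoate, C5 isopropyl, C6 4-hydroxytiglate) is disconnected at C1–C6 and C4–C5, because its C2=C3 alkene sits between the three contiguous stereocentres C4, C5 and C6, the signature of a [4+2] adduct. One catalytic asymmetric Diels–Alder reaction closes the carbocycle and sets C4, C5 and C6 together, with a sacrificial centre at C1. The diene is a C1=C2–C3=C4 silyl dienol ether whose C1 and C7 oxygens are locked in an acetonide ring; the dienophile is an (E)-β-acyloxy methyl enone that already carries the complete C6 ester. Afterwards acetyl becomes isopropyl and the acetonide is unmasked to ketone and alcohol.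

Key step: step 8

Numbering used throughout (target numbering): C1 = ring ketone carbon, C2 = alkene carbon bearing C7 (the CH2OH carbon), C3 = alkene CH, C4 = CH–O-propanoyl, C5 = CH–isopropyl, C6 = CH–O-acyl. "α" is the ring face that carries the C4 oxygen. The target is 4S,5S,6R: C4–O and C5–isopropyl cis (α), C6–O trans to both (β).

Assumption: the facial preference of the (S)-configured catalyst is assigned from the boron–carbonyl / α-C–H···O two-point binding picture for enones. It would be confirmed on the first batch (Mosher ester analysis at 19); the (R)-catalyst is the direct remedy should the sense prove opposite.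

**Step 1**
Reactants: 1 2,2-dimethyl-1,3-dioxan-5-one; 2 N-methoxy-N-methyl-2-(triphenylphosphoranylidene)acetamide
Product: 3 2-(2,2-dimethyl-1,3-dioxan-5-ylidene)-N-methoxy-N-methylacetamide
Conditions: PhMe, 80 °C
Reagents that add atoms: none
Why: Wittig olefination: the α,α'-dialkoxy ketone is unusually electrophilic and condenses readily with carbonyl-stabilised ylides, and because the ketone is symmetric the new alkene has no E/Z issue and no stereocentre.

**Step 2**
Reactants: 3 2-(2,2-dimethyl-1,3-dioxan-5-ylidene)-N-methoxy-N-methylacetamide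
Product: 5 2-(2,2-dimethyl-1,3-dioxan-5-ylidene)acetaldehyde, via aluminium hemiaminal 4 (not isolated)
Conditions: iBu2AlH (1.2 equiv), THF, −78 °C; aq. potassium sodium tartrate (KNaC4H4O6) work-up
Reagents that add atoms: none
Why: Reduction of an N-methoxy-N-methylamide (Weinreb amide): the chelated tetrahedral aluminium adduct 4 survives until the neutral tartrate work-up, so reduction should stop at the enal with the acetonide untouched.

**Step 3**
Reactants: 5 2-(2,2-dimethyl-1,3-dioxan-5-ylidene)acetaldehyde
Product: 6 2,2-dimethyl-5-[(E)-2-(triethylsilyloxy)ethenyl]-4H-1,3-dioxine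
Conditions: Et3SiOTf (1.2 equiv), Et3N (2 equiv), Et2O, −78 → 0 °C; filtration through Et3N-deactivated alumina
Reagents that add atoms: triethylsilyl trifluoromethanesulfonate, CC[Si](CC)(CC)OS(=O)(=O)C(F)(F)F
Why: Soft enolisation (O-silylation, then γ-deprotonation) to a silyl dienol ether: either γ-CH2–O group gives the same ring enol ether, and the preferred s-trans silyloxocarbenium ion should deliver the (E)-configured C3=C4 enol ether.

**Step 4**
Reactants: 7 1,4-dioxane-2,5-diol (glycolaldehyde dimer); 8 ethyl 2-(triphenylphosphoranylidene)propanoate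
Product: 10 ethyl (E)-4-hydroxy-2-methylbut-2-enoate, via glycolaldehyde 9 (not isolated)
Conditions: CH2Cl2, 40 °C
Reagents that add atoms: none
Why: Wittig olefination of the monomeric aldehyde released from its dimer with an α-branched stabilised ylide, which should give the (E)-trisubstituted enoate under the usual thermodynamic control of such ylides.

**Step 5**
Reactants: 10 ethyl (E)-4-hydroxy-2-methylbut-2-enoate
Product: 11 ethyl (E)-4-[(tert-butyldiphenylsilyl)oxy]-2-methylbut-2-enoate
Conditions: tBuPh2SiCl, imidazole, CH2Cl2, 0 °C → rt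
Reagents that add atoms: tert-butyl(chloro)diphenylsilane, CC(C)(C)[Si](Cl)(c1ccccc1)c1ccccc1
Why: Imidazole-promoted silylation of an unhindered primary allylic alcohol, giving an ether that later withstands base, mild acid and buffered fluoride.

**Step 6**
Reactants: 11 ethyl (E)-4-[(tert-butyldiphenylsilyl)oxy]-2-methylbut-2-enoate
Product: 13 (E)-4-[(tert-butyldiphenylsilyl)oxy]-2-methylbut-2-enoic acid, via lithium carboxylate 12 (not isolated)
Conditions: LiOH·H2O, THF/H2O (3:1), rt; then 1 M HCl to pH 3, 0 °C
Reagents that add atoms: lithium hydroxide, [Li+].[OH-]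
Why: Ester saponification by acyl–oxygen cleavage, which the tert-butyldiphenylsilyl ether tolerates at room temperature and which cannot isomerise the trisubstituted (E)-alkene.

**Step 7**
Reactants: 13 (E)-4-[(tert-butyldiphenylsilyl)oxy]-2-methylbut-2-enoic acid; 14 but-3-yn-2-one
Product: 15 (E)-3-oxobut-1-en-1-yl (E)-4-[(tert-butyldiphenylsilyl)oxy]-2-methylbut-2-enoate
Conditions: N-methylmorpholine (0.2 equiv), CH2Cl2, 0 °C → rt
Reagents that add atoms: none
Why: Tertiary-amine-catalysed conjugate (oxa-Michael) addition of a carboxylic acid to an ynone, in which the amine adds first and the carboxylate then displaces it from the β-ammonium enone to give the more stable (E)-β-acyloxy enone.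

**Step 8**
Reactants: 6 2,2-dimethyl-5-[(E)-2-(triethylsilyloxy)ethenyl]-4H-1,3-dioxine (1.5 equiv); 15 (E)-3-oxobut-1-en-1-yl (E)-4-[(tert-butyldiphenylsilyl)oxy]-2-methylbut-2-enoate
Product: 16 (6S,7R,8R,8aR)-7-acetyl-2,2-dimethyl-6-(triethylsilyloxy)-6,7,8,8a-tetrahydro-4H-1,3-benzodioxin-8-yl (E)-4-[(tert-butyldiphenylsilyl)oxy]-2-methylbut-2-enoate (target numbering: acetonide across the C1 and C7 oxygens; C1–O, C4–OSiEt3 and C5–acetyl all α, C6–O-acyl β)
Conditions: (S)-1-(2-methylphenyl)-3,3-diphenyltetrahydro-1H,3H-pyrrolo[1,2-c][1,3,2]oxazaborole (24 mol %), HN(SO2CF3)2 (20 mol %), CH2Cl2, −78 → −40 °C; Et3N quench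
Reagents that add atoms: none
Why: Proposed new method: the N-protonated oxazaborolidine binds the acetyl oxygen of 15 at boron (the enone C5–H resting on the ring oxygen), lowers the enone LUMO, and diene 6 adds suprafacially on both partners in a concerted but asynchronous [4+2] step in which C1–C6 bonding (donor-activated diene terminus to the enone β-carbon) runs ahead of C4–C5 bonding. The closest established reaction types are Lewis-acid-promoted cycloadditions of 1-silyloxydienes with β-acyloxy enones and oxazaborolidinium-catalysed cycloadditions of simple dienes with enones; an acetal-bridged 1,4-dioxygenated diene has not been used in this way. The cyclohexene ring C1–C6 is closed by this intermolecular endo π4s+π2s union, the existing dioxine ring simply ending up fused to it at C1–C2. C1 and C4 (oxygens cis) are fixed by the ring-locked C1=C2 geometry and the (E)-enol ether, C5 relative to C6 (trans) by the (E)-enone, C5 relative to C4 (cis) by the endo position of the boron-bound acetyl group, and the absolute sense by the catalyst, whose stacked phenyl group is expected in the (S)-series to leave open the C5-Si/C6-Si face that leads to the required 4S series. The step needs C1-to-C6 regiochemistry, endo approach and one enone face: attack through C1 develops an allyl cation stabilised at both ends (tertiary C2, silyloxy-bearing C4), whereas attack through C4 would leave the C7 branch on the central carbon and rely on the inductively weakened acetal oxygen, and keeping HN(SO2CF3)2 substoichiometric to the oxazaborolidine should spare the acid-labile diene.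

**Step 9**
Reactants: 16 Diels–Alder adduct (C5 acetyl)
Product: 17 C5 prop-1-en-2-yl analogue of 16 (acetyl C=O replaced by C=CH2; all stereocentres as in 16)
Conditions: Zn, CH2Br2, TiCl4 (reagent pre-aged in THF at 5 °C); then 16, CH2Cl2, 0 °C → rt
Reagents that add atoms: dibromomethane, BrCBr
Why: Takai–Lombardo methylenation: the non-basic zinc/titanium methylene reagent converts enolisable ketones into 1,1-disubstituted alkenes without epimerising the α-centre (C5) and leaves esters, silyl ethers and the acetonide alone.

**Step 10**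
Reactants: 17 C5 prop-1-en-2-yl compound
Product: 18 C5 isopropyl compound (acetonide, C4–OSiEt3, C6 ester; stereocentres as in 16)
Conditions: H2 (1 atm), RhCl(PPh3)3 (10 mol %), PhH, rt
Reagents that add atoms: none
Why: Homogeneous hydrogenation with RhCl(PPh3)3, which discriminates sterically and should saturate only the 1,1-disubstituted isopropenyl alkene, leaving the trisubstituted ring alkene and the trisubstituted conjugated ester alkene; no stereocentre is created.

**Step 11**
Reactants: 18 C5 isopropyl compound
Product: 19 C4 alcohol (acetonide, C5 isopropyl, C6 ester, side-chain silyl ether retained; C4–OH α)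
Conditions: HF·pyridine, pyridine, THF, 0 °C
Reagents that add atoms: none
Why: Fluoride-mediated desilylation in which the secondary triethylsilyl ether is cleaved far faster than the primary tert-butyldiphenylsilyl ether, the pyridine buffer protecting the acetonide; C4 keeps its configuration because only the Si–O bond breaks.

**Step 12**
Reactants: 19 C4 alcohol
Product: 20 C4 propanoate (acetonide, C5 isopropyl, C6 ester with side-chain silyl ether)
Conditions: (EtCO)2O, Et3N, 4-(dimethylamino)pyridine (10 mol %), CH2Cl2, 0 °C → rt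
Reagents that add atoms: propanoic anhydride, CCC(=O)OC(=O)CC
Why: Nucleophile-catalysed acylation of the secondary allylic alcohol with retention at C4; the trans-1,3 disposition of the C4 hydroxyl and the C6 ester disfavours acyl migration.

**Step 13**
Reactants: 20 C4 propanoate acetonide
Product: 21 C1,C7-diol (C1–OH α; C4 propanoate, C5 isopropyl, C6 ester)
Conditions: AcOH/THF/H2O (3:1:1), 35 °C
Reagents that add atoms: none
Why: Acid-catalysed hydrolysis of the isopropylidene acetal, mild enough to leave the three esters and the tert-butyldiphenylsilyl ether intact and too weakly acidic to drive C6-to-C1 acyl migration.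

**Step 14**
Reactants: 21 C1,C7-diol
Product: 22 C7 tert-butyldimethylsilyl ether with free C1–OH
Conditions: tBuMe2SiCl (1.1 equiv), imidazole, CH2Cl2, −20 → 0 °C
Reagents that add atoms: tert-butyl(chloro)dimethylsilane, CC(C)(C)[Si](C)(C)Cl
Why: Sterically controlled silylation, the primary allylic C7 hydroxyl reacting much faster than the secondary C1 hydroxyl flanked by C2 and the acylated C6.

**Step 15**
Reactants: 22 C7 silyl ether, C1 alcohol
Product: 23 bis-silylated enone (C1 ketone; C7–OSiMe2tBu; side-chain OSiPh2tBu)
Conditions: Dess–Martin periodinane (1,1,1-triacetoxy-1,1-dihydro-1,2-benziodoxol-3(1H)-one), CH2Cl2, 0 °C → rt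
Reagents that add atoms: none
Why: Dess–Martin oxidation of the secondary allylic alcohol to the enone under non-basic conditions, which erases the auxiliary C1 centre without epimerising the now α-acyloxy C6 centre.

**Step 16**
Reactants: 23 bis-silylated enone
Product: 24 (4S,5S,6R)-2-(hydroxymethyl)-6-{[(E)-4-hydroxy-2-methylbut-2-enoyl]oxy}-5-(propan-2-yl)-4-(propanoyloxy)cyclohex-2-en-1-one (CNP0285949.1)
Conditions: HF·pyridine, pyridine, THF, 0 °C → rt
Reagents that add atoms: none
Why: Fluoride-mediated cleavage of both primary silyl ethers under buffered, non-basic conditions, which avoids acyl migration, β-elimination and C6 epimerisation of the α-acyloxy enone.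

**Compound list**

1 | 2,2-dimethyl-1,3-dioxan-5-one | CC1(C)OCC(=O)CO1 | starting material
2 | N-methoxy-N-methyl-2-(triphenylphosphoranylidene)acetamide | CON(C)C(=O)C=P(c1ccccc1)(c1ccccc1)c1ccccc1 | starting material
3 | 2-(2,2-dimethyl-1,3-dioxan-5-ylidene)-N-methoxy-N-methylacetamide | CON(C)C(=O)C=C1COC(C)(C)OC1 | intermediate
4 | O-(diisobutylaluminio) N-methoxy-N-methyl hemiaminal of 5 (tetrahedral reduction adduct) | CON(C)C(O[Al](CC(C)C)CC(C)C)C=C1COC(C)(C)OC1 | intermediate (not isolated)
5 | 2-(2,2-dimethyl-1,3-dioxan-5-ylidene)acetaldehyde | O=CC=C1COC(C)(C)OC1 | intermediate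
6 | 2,2-dimethyl-5-[(E)-2-(triethylsilyloxy)ethenyl]-4H-1,3-dioxine | CC[Si](CC)(CC)O/C=C/C1=COC(C)(C)OC1 | intermediate
7 | 1,4-dioxane-2,5-diol (glycolaldehyde dimer) | OC1COC(O)CO1 | starting material
8 | ethyl 2-(triphenylphosphoranylidene)propanoate | CCOC(=O)C(C)=P(c1ccccc1)(c1ccccc1)c1ccccc1 | starting material
9 | glycolaldehyde (hydroxyacetaldehyde) | OCC=O | intermediate (not isolated)
10 | ethyl (E)-4-hydroxy-2-methylbut-2-enoate | CCOC(=O)/C(C)=C/CO | intermediate
11 | ethyl (E)-4-[(tert-butyldiphenylsilyl)oxy]-2-methylbut-2-enoate | CCOC(=O)/C(C)=C/CO[Si](c1ccccc1)(c1ccccc1)C(C)(C)C | intermediate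
12 | lithium (E)-4-[(tert-butyldiphenylsilyl)oxy]-2-methylbut-2-enoate | [Li+].[O-]C(=O)/C(C)=C/CO[Si](c1ccccc1)(c1ccccc1)C(C)(C)C | intermediate (not isolated)
13 | (E)-4-[(tert-butyldiphenylsilyl)oxy]-2-methylbut-2-enoic acid | OC(=O)/C(C)=C/CO[Si](c1ccccc1)(c1ccccc1)C(C)(C)C | intermediate
14 | but-3-yn-2-one | CC(=O)C#C | starting material
15 | (E)-3-oxobut-1-en-1-yl (E)-4-[(tert-butyldiphenylsilyl)oxy]-2-methylbut-2-enoate | CC(=O)/C=C/OC(=O)/C(C)=C/CO[Si](c1ccccc1)(c1ccccc1)C(C)(C)C | intermediate
16 | (6S,7R,8R,8aR)-7-acetyl-2,2-dimethyl-6-(triethylsilyloxy)-6,7,8,8a-tetrahydro-4H-1,3-benzodioxin-8-yl (E)-4-[(tert-butyldiphenylsilyl)oxy]-2-methylbut-2-enoate | CC[Si](CC)(CC)O[C@H]1C=C2COC(C)(C)O[C@H]2[C@H](OC(=O)/C(C)=C/CO[Si](c3ccccc3)(c3ccccc3)C(C)(C)C)[C@H]1C(C)=O | intermediate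
17 | C5 prop-1-en-2-yl analogue of 16 (stereocentres unchanged) | CC[Si](CC)(CC)O[C@H]1C=C2COC(C)(C)O[C@H]2[C@H](OC(=O)/C(C)=C/CO[Si](c3ccccc3)(c3ccccc3)C(C)(C)C)[C@H]1C(C)=C | intermediate
18 | C5 isopropyl analogue of 16 (stereocentres unchanged) | CC[Si](CC)(CC)O[C@H]1C=C2COC(C)(C)O[C@H]2[C@H](OC(=O)/C(C)=C/CO[Si](c3ccccc3)(c3ccccc3)C(C)(C)C)[C@H]1C(C)C | intermediate
19 | C4 alcohol: 18 without the triethylsilyl group (C4–OH α) | O[C@H]1C=C2COC(C)(C)O[C@H]2[C@H](OC(=O)/C(C)=C/CO[Si](c3ccccc3)(c3ccccc3)C(C)(C)C)[C@H]1C(C)C | intermediate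
20 | C4 propanoate of 19 | CCC(=O)O[C@H]1C=C2COC(C)(C)O[C@H]2[C@H](OC(=O)/C(C)=C/CO[Si](c3ccccc3)(c3ccccc3)C(C)(C)C)[C@H]1C(C)C | intermediate
21 | C1,C7-diol: 20 without the acetonide (C1–OH α, cis to the C4 propanoate) | CCC(=O)O[C@H]1C=C(CO)[C@@H](O)[C@H](OC(=O)/C(C)=C/CO[Si](c2ccccc2)(c2ccccc2)C(C)(C)C)[C@H]1C(C)C | intermediate
22 | C7 tert-butyldimethylsilyl ether of 21 (C1–OH free) | CCC(=O)O[C@H]1C=C(CO[Si](C)(C)C(C)(C)C)[C@@H](O)[C@H](OC(=O)/C(C)=C/CO[Si](c2ccccc2)(c2ccccc2)C(C)(C)C)[C@H]1C(C)C | intermediate
23 | bis-silylated enone: C1 ketone, C7–OSiMe2tBu, C4 propanoate, C5 isopropyl, C6 (E)-4-(tert-butyldiphenylsilyloxy)-2-methylbut-2-enoate | CCC(=O)O[C@H]1C=C(CO[Si](C)(C)C(C)(C)C)C(=O)[C@H](OC(=O)/C(C)=C/CO[Si](c2ccccc2)(c2ccccc2)C(C)(C)C)[C@H]1C(C)C | intermediate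
24 | (4S,5S,6R)-2-(hydroxymethyl)-6-{[(E)-4-hydroxy-2-methylbut-2-enoyl]oxy}-5-(propan-2-yl)-4-(propanoyloxy)cyclohex-2-en-1-one | CCC(=O)O[C@H]1C=C(CO)C(=O)[C@H](OC(=O)/C(C)=C/CO)[C@H]1C(C)C | target

**Step count and risk**

Total step count: 16. Longest linear sequence: 13 steps (steps 4–7, then 8–16); the diene arm (steps 1–3) joins at step 8.

Steps most likely to fail:

1. Step 8 (carries the label). Process: bond formation through the wrong diene terminus (C4 to C6), or acid-induced desilylation and silyl transfer that open an achiral silyl-triflimide-catalysed channel and erode facial control. Fallback (absolute configuration from resolution instead of catalyst control): set out from 6 and 15 and run the cycloaddition thermally without any acid (PhMe, 80 °C, 2,6-di-tert-butyl-4-methylphenol, base-washed glass). This is the established thermal endo mode of 1-silyloxydienes with activated enones and should give racemic adduct, that is 16 accompanied by its mirror image, the enantiomeric adduct F1. Preparative chromatography on a chiral stationary phase (amylose tris(3,5-dimethylphenylcarbamate), supercritical CO2/iPrOH) separates the two, and the route is rejoined at 16.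

2. Step 3. Process: incomplete (E)-control during soft enolisation and hydrolytic or acid-triggered loss of the silyl dienol ether on isolation. Fallback: set out from 5; enol acetylation (Ac2O, Et3N, 4-(dimethylamino)pyridine, PhMe, 80 °C) gives the robust, chromatographable (E)-dienyl acetate F2, which is purified as the single (E)-isomer. MeLi (2 equiv, THF, −78 → 0 °C) then cleaves the acetate to lithium dienolate F3 with retention of enolate geometry, and Et3SiCl added to the same flask silylates it on oxygen, returning to 6 immediately before use.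

3. Step 9. Process: titanium-induced epimerisation at C5 or β-elimination of the C6 acyloxy group, or stalled conversion of the congested ketone. Fallback (Peterson olefination in two stages): set out from 16; Me3SiCH2Li/CeCl3 (THF, −78 °C; weakly basic organocerium addition, chemoselective for the ketone) gives β-hydroxysilane F4. HF·pyridine (THF, 0 °C → rt) triggers anti-elimination of the β-hydroxysilane and at the same time removes the C4 triethylsilyl group, giving isopropenyl alcohol F5. Hydrogenation (H2, RhCl(PPh3)3, PhH) then rejoins the route at 19.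

**Further compounds**

F1 | step 8 | enantiomer of 16, (6R,7S,8S,8aS)-7-acetyl-2,2-dimethyl-6-(triethylsilyloxy)-6,7,8,8a-tetrahydro-4H-1,3-benzodioxin-8-yl (E)-4-[(tert-butyldiphenylsilyl)oxy]-2-methylbut-2-enoate | CC[Si](CC)(CC)O[C@@H]1C=C2COC(C)(C)O[C@@H]2[C@@H](OC(=O)/C(C)=C/CO[Si](c3ccccc3)(c3ccccc3)C(C)(C)C)[C@@H]1C(C)=O
F2 | step 3 | (E)-2-(2,2-dimethyl-4H-1,3-dioxin-5-yl)ethenyl acetate | CC(=O)O/C=C/C1=COC(C)(C)OC1
F3 | step 3 | lithium (E)-2-(2,2-dimethyl-4H-1,3-dioxin-5-yl)ethenolate | [Li+].[O-]/C=C/C1=COC(C)(C)OC1
F4 | step 9 | β-hydroxysilane: 16 with the C5 acetyl group converted into 2-hydroxy-1-(trimethylsilyl)propan-2-yl (carbinol centre undefined) | CC[Si](CC)(CC)O[C@H]1C=C2COC(C)(C)O[C@H]2[C@H](OC(=O)/C(C)=C/CO[Si](c3ccccc3)(c3ccccc3)C(C)(C)C)[C@H]1C(C)(O)C[Si](C)(C)C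
F5 | step 9 | isopropenyl alcohol: 17 without the triethylsilyl group (C4–OH α) | O[C@H]1C=C2COC(C)(C)O[C@H]2[C@H](OC(=O)/C(C)=C/CO[Si](c3ccccc3)(c3ccccc3)C(C)(C)C)[C@H]1C(C)=C
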